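The ten-membered carbocycle is not closed directly: its C1–C10 bond is made last, by excising a sulfur atom. An eleven-membered cyclic sulfone, in which SO2 bridges C1 and C10, undergoes Ramberg–Bäcklund contraction. In one operation this forges C1–C10, shrinks the ring to the germacrane size and leaves the ring-cis trisubstituted C1=C10 olefin with C14 as a free allylic alcohol on C10, the exact handle for the C1–C10 epoxide of the target. The precursor is the trans C6–C7 γ-lactone fused to that thiacycle, carrying the C4=C5 olefin, silyl ethers on O8 and O15, and the C14 hydroxyl on the sulfone α-carbon C10.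

Key step: step 19

Remark: atom labels C1–C15 are those of the germacranolide target throughout, and (S)-4-methoxybenzyl glycidyl ether (4) is treated as a purchasable epoxide (PMB = 4-methoxybenzyl, TBS = tert-butyldimethylsilyl, TES = triethylsilyl).

Step 1
Reactants: 1 (S)-5-(hydroxymethyl)furan-2(5H)-one
Product: 2 TBS butenolide
Conditions: TBSCl, imidazole, CH2Cl2, 0 °C → rt
Reagents that add atoms: tert-butyldimethylsilyl chloride, CC(C)(C)[Si](C)(C)Cl
Why: Silyl ether formation at the primary hydroxyl with a weak amine base should leave the base-sensitive butenolide and its C6 stereocentre untouched.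

Step 2
Reactants: 3 1,3-dithiane; 4 (S)-4-methoxybenzyl glycidyl ether
Product: 7 dithiane TES ether (10S), via 2-lithio-1,3-dithiane 5 (not isolated), via lithium alkoxide 6 (not isolated)
Conditions: n-BuLi, THF, −30 °C; 4, −30 → 0 °C; then TESCl, 0 °C
Reagents that add atoms: triethylsilyl chloride, CC[Si](CC)(CC)Cl
Why: Dithiane umpolung alkylation: the lithiated dithiane opens the epoxide at its unsubstituted carbon (SN2), so the epoxide stereocentre becomes the C10 carbinol unchanged, and the alkoxide is silylated in the same flask.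

Step 3
Reactants: 7 dithiane TES ether; 2 TBS butenolide
Product: 10 hydroxy dithiane lactone, via lithiated dithiane 8 (not isolated), via TES-protected adduct 9 (not isolated)
Conditions: t-BuLi, THF–HMPA (9:1), −78 °C; 2, −78 °C; AcOH quench; then PPTS (cat.), MeOH, 0 °C
Reagents that add atoms: none
Why: Dithiane Michael addition: the soft, HMPA-solvated 2-alkyl-2-lithiodithiane should add 1,4 to the butenolide anti to the C6 silyloxymethyl group, which sets C7 with C8 trans to C5, and mild acid then cleaves the secondary TES ether faster than the primary TBS ether.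

Step 4
Reactants: 10 hydroxy dithiane lactone
Product: 11 β-hydroxy ketone
Conditions: I2, NaHCO3, MeCN–H2O (4:1), 0 °C
Reagents that add atoms: water, O
Why: Iodine-mediated dithioacetal hydrolysis under bicarbonate buffering should unveil the C8 ketone quickly and cold, without base strong enough to expel the β-acyloxy group at C6 or to epimerise C7.

Step 5
Reactants: 11 β-hydroxy ketone
Product: 12 anti acetate alcohol (8S,10S)
Conditions: SmI2 (0.3 equiv), MeCHO (8 equiv), THF, −10 °C
Reagents that add atoms: acetaldehyde, CC=O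
Why: Evans–Tishchenko reduction: the samarium-bound hemiacetal of the C10 hydroxyl and acetaldehyde delivers hydride intramolecularly through a chair-like transition state, which should set C8 as S, anti to C10, and leave C10 as its acetate, so the two carbinols emerge already differentiated.

Step 6
Reactants: 12 anti acetate alcohol
Product: 13 C8 TBS ether
Conditions: TBSOTf, 2,6-lutidine, CH2Cl2, −78 °C
Reagents that add atoms: tert-butyldimethylsilyl triflate, CC(C)(C)[Si](C)(C)OS(=O)(=O)C(F)(F)F
Why: Silylation of the hindered secondary C8 hydroxyl with a silyl triflate and a hindered base at low temperature should outrun acyl migration or translactonisation.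

Step 7
Reactants: 13 C8 TBS ether
Product: 14 C5 primary alcohol
Conditions: HF·pyridine, pyridine, THF, 0 °C
Reagents that add atoms: none
Why: Selective desilylation: buffered fluoride should cleave the unhindered primary silyl ether at O5 well before the hindered secondary one at O8, with acetate, PMB ether and lactone inert.

Step 8
Reactants: 14 C5 primary alcohol
Product: 15 C5 aldehyde
Conditions: Dess–Martin periodinane, CH2Cl2, 0 °C → rt
Reagents that add atoms: none
Why: Dess–Martin oxidation is near neutral, so the α-acyloxy aldehyde should form without over-oxidation; any epimerisation at C6 would return to the favoured trans lactone.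

Step 9
Reactants: 16 1-bromo-4-chlorobutane
Product: 17 (4-chlorobutyl)triphenylphosphonium bromide
Conditions: PPh3, toluene, 110 °C
Reagents that add atoms: triphenylphosphine, c1ccc(cc1)P(c1ccccc1)c1ccccc1
Why: SN2 quaternisation of the phosphine, in which bromide is displaced much faster than chloride, so the C1 chloride is kept.

Step 10
Reactants: 17 (4-chlorobutyl)triphenylphosphonium bromide
Product: 19 formyl ylide, via chlorobutylidene ylide 18 (not isolated)
Conditions: KN(SiMe3)2, THF, −78 °C; cannulate into HCO2Et, −78 → 0 °C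
Reagents that add atoms: ethyl formate, CCOC=O
Why: Ylide C-formylation: the non-stabilised ylide is acylated by the formate, the liberated ethoxide deprotonates the formylphosphonium ion to the stabilised ylide, and the low temperature should keep the ylide from displacing its own chloride.

Step 11
Reactants: 15 C5 aldehyde; 19 formyl ylide
Product: 20 (E)-enal
Conditions: toluene, 50 °C
Reagents that add atoms: none
Why: Wittig olefination with a formyl-stabilised ylide should give the (E)-2-alkyl enal, placing C15 trans and C3 cis to C6, which is the ring-cis C4=C5 geometry of the target.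

Step 12
Reactants: 20 (E)-enal
Product: 21 C15 allylic alcohol
Conditions: NaBH4, CeCl3·7H2O, MeOH, −78 °C
Reagents that add atoms: none
Why: Luche reduction is 1,2-selective for the enal and should leave lactone, acetate and alkyl chloride untouched at this temperature.

Step 13
Reactants: 21 C15 allylic alcohol
Product: 22 C15 TBS ether
Conditions: TBSCl, imidazole, CH2Cl2, rt
Reagents that add atoms: tert-butyldimethylsilyl chloride, CC(C)(C)[Si](C)(C)Cl
Why: Routine silyl ether formation at the primary allylic hydroxyl, the only free hydroxyl present.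

Step 14
Reactants: 22 C15 TBS ether
Product: 23 C10 alcohol
Conditions: K2CO3, MeOH, 0 °C
Reagents that add atoms: none
Why: Carbonate-catalysed transesterification should remove the secondary acetate, while the γ-lactone is the thermodynamically preferred form under these conditions and the silyl ethers are inert.

Step 15
Reactants: 23 C10 alcohol; 24 thioacetic acid
Product: 25 C10 thioacetate (10R)
Conditions: PPh3, DIAD, THF, 0 °C → rt
Reagents that add atoms: none
Why: Mitsunobu thioesterification: thioacetate displaces the C10 oxyphosphonium ion with inversion (SN2), giving 10R, a configuration that is of no later consequence.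

Step 16
Reactants: 25 C10 thioacetate
Product: 27 eleven-membered sulfide, via cesium thiolate 26 (not isolated)
Conditions: Cs2CO3, NaI (cat.), degassed MeOH–DMF (1:9), slow addition to 2 mM, 40 °C
Reagents that add atoms: none
Why: Thioether macrocyclisation: methanolysis frees the thiolate, which should close the ring by iodide-assisted SN2 on the primary C1 chloride (11-exo-tet) under high dilution, helped by the long C–S bonds and the ring-cis C4=C5 olefin.

Step 17
Reactants: 27 eleven-membered sulfide
Product: 28 sulfone PMB ether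
Conditions: (NH4)6Mo7O24·4H2O (cat.), 30% H2O2, EtOH, 0 °C → rt
Reagents that add atoms: hydrogen peroxide, OO
Why: Molybdate-catalysed peroxide oxidation should take the sulfide through the sulfoxide to the sulfone without epoxidising the trisubstituted olefin, which carries no free allylic hydroxyl at this stage.

Step 18
Reactants: 28 sulfone PMB ether
Product: 29 sulfone alcohol
Conditions: DDQ, CH2Cl2–pH 7 buffer, 0 °C
Reagents that add atoms: none
Why: Oxidative PMB cleavage (benzylic hydride abstraction, then hydrolysis of the oxocarbenium ion) should free the C14 hydroxyl while silyl ethers, sulfone and lactone stay intact.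

Step 19
Reactants: 29 sulfone alcohol
Product: 34 ten-membered diene lactone, via ring-opened carboxylate 30 (not isolated), via bromo sulfone 31 (not isolated), via episulfone 32 (not isolated), via diene carboxylate 33 (not isolated)
Conditions: KOH/Al2O3, t-BuOH–THF, rt; then BrCl2C–CCl2Br, 0 °C → rt; then 1 M HCl to pH 3
Reagents that add atoms: none
Why: Hydroxide first opens the lactone to the C12 carboxylate (so C11 cannot be halogenated) and turns the C14 hydroxyl into its alkoxide; the α-sulfonyl carbanion at the unbranched C1 is then brominated by the positive-halogen donor, the C10 carbanion displaces bromide to give the episulfone, SO2 is lost to form the C1=C10 bond, and acidification re-closes the γ-lactone onto O6 because O8 is blocked as its silyl ether. This is a Ramberg–Bäcklund reaction with in situ α-halogenation, a known way to contract cyclic sulfones to medium- and large-ring cycloalkenes. The only new ring bond is C1–C10, made by a 3-exo-tet closure to the transient thiirane dioxide, so the ten-membered carbocycle arises by contraction of the eleven-membered thiacycle and not by an end-to-end cyclisation. No stereocentre is created and the C10 centre is erased, so both C10 epimers and both C1 bromides converge. The step needs the ring-cis olefin (C2 and C9 cis), which rests on the kinetic preference for the cis-fused episulfone and on the strain a ring-trans trisubstituted olefin would cost in a ten-membered ring that already holds the cis C4=C5 olefin and the trans lactone. It also needs C14 to stay on C10: as the alkoxide the free hydroxyl cannot be expelled from the C10 carbanion, whereas an ether there would invite β-elimination.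

Step 20
Reactants: 34 ten-membered diene lactone
Product: 37 methylene lactone, via Mannich base 35 (not isolated), via ammonium iodide 36 (not isolated)
Conditions: LiN(SiMe3)2 (2.5 equiv), THF, −78 °C; CH2=NMe2+ I−, −78 → 0 °C; H2O; then MeI, MeOH, rt; then NaHCO3 (aq.), EtOAc
Reagents that add atoms: Eschenmoser's salt (N,N-dimethylmethyleneiminium iodide), C=[N+](C)C.[I-]
Why: Mannich aminomethylation of the lactone enolate (the C14 hydroxyl being held as its alkoxide by the extra base), N-methylation and Hofmann-type elimination should install the exocyclic C11=C13 methylene, the transient C11 centre being destroyed again.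

Step 21
Reactants: 37 methylene lactone
Product: 38 epoxy alcohol (1R,10R)
Conditions: Ti(OiPr)4, D-(−)-diethyl tartrate, t-BuOOH, 4 Å MS, CH2Cl2, −20 °C
Reagents that add atoms: tert-butyl hydroperoxide, CC(C)(C)OO
Why: Sharpless asymmetric epoxidation: the titanium–tartrate complex binds the C14 allylic alkoxide and delivers oxygen to one face of C1=C10, and D-(−)-tartrate gives the series enantiomeric to the (2S,3S)-epoxy alcohols formed with L-(+)-tartrate from (E)-allylic alcohols, that is 1R,10R here, while the C4=C5 olefin (no free allylic hydroxyl) and the electron-poor methylene lactone should not react.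

Step 22
Reactants: 38 epoxy alcohol
Product: 39 triol
Conditions: HF·pyridine, pyridine, THF, 0 °C → rt
Reagents that add atoms: none
Why: Fluoride-driven desilylation of both TBS ethers, buffered with pyridine so that the medium should neither open the epoxide nor trigger alkoxide-mediated translactonisation or addition to the methylene lactone.

Step 23
Reactants: 39 triol
Product: 40 enal diol
Conditions: MnO2, CH2Cl2, rt
Reagents that add atoms: none
Why: Allylic oxidation with MnO2 should touch only the C15 hydroxyl, because the C14 hydroxyl is now an epoxy carbinol and the C8 hydroxyl is a saturated secondary alcohol.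

Step 24
Reactants: 40 enal diol
Product: 41 CNP0211286.1
Conditions: Ac2O, pyridine, DMAP (cat.), CH2Cl2, 0 °C → rt
Reagents that add atoms: acetic anhydride, CC(=O)OC(C)=O
Why: Nucleophile-catalysed acylation of the primary C14 and secondary C8 hydroxyls completes the target without touching any stereocentre.

Compound list
1 | (S)-5-(hydroxymethyl)furan-2(5H)-one | O=C1C=C[C@@H](CO)O1 | starting material
2 | (S)-5-{[(tert-butyldimethylsilyl)oxy]methyl}furan-2(5H)-one | O=C1C=C[C@@H](CO[Si](C)(C)C(C)(C)C)O1 | intermediate
3 | 1,3-dithiane | C1CSCSC1 | starting material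
4 | (S)-2-{[(4-methoxybenzyl)oxy]methyl}oxirane | COc1ccc(COC[C@@H]2CO2)cc1 | starting material
5 | 2-lithio-1,3-dithiane | [Li]C1SCCCS1 | intermediate
6 | lithium (S)-1-(1,3-dithian-2-yl)-3-[(4-methoxybenzyl)oxy]propan-2-olate | [Li]O[C@@H](CC1SCCCS1)COCc1ccc(OC)cc1 | intermediate
7 | (S)-2-{3-[(4-methoxybenzyl)oxy]-2-[(triethylsilyl)oxy]propyl}-1,3-dithiane (C8 = dithiane carbon, 10S) | CC[Si](CC)(CC)O[C@@H](CC1SCCCS1)COCc1ccc(OC)cc1 | intermediate
8 | 2-lithio derivative of 7 | CC[Si](CC)(CC)O[C@@H](CC1([Li])SCCCS1)COCc1ccc(OC)cc1 | intermediate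
9 | TES-protected adduct: γ-lactone with CH2OTBS on C6 (configured as in 1) and, trans to it on C7, the dithiane carbon C8 bearing CH2–CH(OTES)–CH2OPMB (10S) | O=C1C[C@H](C2(C[C@H](O[Si](CC)(CC)CC)COCc3ccc(OC)cc3)SCCCS2)[C@@H](CO[Si](C)(C)C(C)(C)C)O1 | intermediate
10 | hydroxy dithiane lactone: as 9 with free C10 hydroxyl (10S) | O=C1C[C@H](C2(C[C@H](O)COCc3ccc(OC)cc3)SCCCS2)[C@@H](CO[Si](C)(C)C(C)(C)C)O1 | intermediate
11 | β-hydroxy ketone: trans lactone with C8 ketone, C10 hydroxyl (10S), C14 OPMB, C5 OTBS | O=C1C[C@H](C(=O)C[C@H](O)COCc2ccc(OC)cc2)[C@@H](CO[Si](C)(C)C(C)(C)C)O1 | intermediate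
12 | anti acetate alcohol: trans lactone with C8 hydroxyl (8S), C10 acetate (10S), C14 OPMB, C5 OTBS | O=C1C[C@H]([C@@H](O)C[C@H](OC(C)=O)COCc2ccc(OC)cc2)[C@@H](CO[Si](C)(C)C(C)(C)C)O1 | intermediate
13 | C8 TBS ether of 12 (8S,10S) | O=C1C[C@H]([C@@H](O[Si](C)(C)C(C)(C)C)C[C@H](OC(C)=O)COCc2ccc(OC)cc2)[C@@H](CO[Si](C)(C)C(C)(C)C)O1 | intermediate
14 | C5 primary alcohol: as 13 with free C5 hydroxyl | O=C1C[C@H]([C@@H](O[Si](C)(C)C(C)(C)C)C[C@H](OC(C)=O)COCc2ccc(OC)cc2)[C@@H](CO)O1 | intermediate
15 | C5 aldehyde: as 14 with C5 formyl on C6 | O=C1C[C@H]([C@@H](O[Si](C)(C)C(C)(C)C)C[C@H](OC(C)=O)COCc2ccc(OC)cc2)[C@@H](C=O)O1 | intermediate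
16 | 1-bromo-4-chlorobutane | ClCCCCBr | starting material
17 | (4-chlorobutyl)triphenylphosphonium bromide | ClCCCC[P+](c1ccccc1)(c1ccccc1)c1ccccc1.[Br-] | intermediate
18 | (4-chlorobutylidene)triphenylphosphorane | ClCCCC=P(c1ccccc1)(c1ccccc1)c1ccccc1 | intermediate
19 | 5-chloro-2-(triphenyl-λ5-phosphanylidene)pentanal | O=CC(CCCCl)=P(c1ccccc1)(c1ccccc1)c1ccccc1 | intermediate
20 | (E)-enal: trans lactone with C5=C4(CHO)–(CH2)3Cl on C6 (C15 trans to C6), C8 OTBS (8S), C10 OAc (10S), C14 OPMB | O=C1C[C@H]([C@@H](O[Si](C)(C)C(C)(C)C)C[C@H](OC(C)=O)COCc2ccc(OC)cc2)[C@@H](/C=C(/C=O)CCCCl)O1 | intermediate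
21 | C15 allylic alcohol: as 20 with CH2OH at C15 | O=C1C[C@H]([C@@H](O[Si](C)(C)C(C)(C)C)C[C@H](OC(C)=O)COCc2ccc(OC)cc2)[C@@H](/C=C(/CO)CCCCl)O1 | intermediate
22 | C15 TBS ether of 21 | O=C1C[C@H]([C@@H](O[Si](C)(C)C(C)(C)C)C[C@H](OC(C)=O)COCc2ccc(OC)cc2)[C@@H](/C=C(/CO[Si](C)(C)C(C)(C)C)CCCCl)O1 | intermediate
23 | C10 alcohol: as 22 with free C10 hydroxyl (10S) | O=C1C[C@H]([C@@H](O[Si](C)(C)C(C)(C)C)C[C@H](O)COCc2ccc(OC)cc2)[C@@H](/C=C(/CO[Si](C)(C)C(C)(C)C)CCCCl)O1 | intermediate
24 | thioacetic S-acid | CC(=O)S | starting material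
25 | C10 thioacetate: as 23 with SAc at C10, inverted (10R) | O=C1C[C@H]([C@@H](O[Si](C)(C)C(C)(C)C)C[C@@H](SC(C)=O)COCc2ccc(OC)cc2)[C@@H](/C=C(/CO[Si](C)(C)C(C)(C)C)CCCCl)O1 | intermediate
26 | cesium thiolate of 25 (C10 thiolate, C1 chloride) | O=C1C[C@H]([C@@H](O[Si](C)(C)C(C)(C)C)C[C@@H]([S-])COCc2ccc(OC)cc2)[C@@H](/C=C(/CO[Si](C)(C)C(C)(C)C)CCCCl)O1.[Cs+] | intermediate
27 | eleven-membered sulfide: S between C1 and C10, fused trans lactone, C4=C5 ring-cis with C15 OTBS, C8 OTBS (8S), C14 OPMB on C10 (10R) | C1C(=O)O[C@@H]2/C=C(/CO[Si](C)(C)C(C)(C)C)CCCS[C@@H](COCc3ccc(OC)cc3)C[C@H](O[Si](C)(C)C(C)(C)C)[C@@H]12 | intermediate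
28 | sulfone PMB ether: S,S-dioxide of 27 | C1C(=O)O[C@@H]2/C=C(/CO[Si](C)(C)C(C)(C)C)CCCS(=O)(=O)[C@@H](COCc3ccc(OC)cc3)C[C@H](O[Si](C)(C)C(C)(C)C)[C@@H]12 | intermediate
29 | sulfone alcohol: eleven-membered cyclic sulfone fused to the trans lactone, free C14 hydroxyl on C10 (10R), TBS ethers on O8 and O15 | C1C(=O)O[C@@H]2/C=C(/CO[Si](C)(C)C(C)(C)C)CCCS(=O)(=O)[C@@H](CO)C[C@H](O[Si](C)(C)C(C)(C)C)[C@@H]12 | intermediate
30 | ring-opened carboxylate: potassium C12 carboxylate of 29 with free C6 hydroxyl | [K+].[O-]C(=O)C[C@H]1[C@H](O)/C=C(/CO[Si](C)(C)C(C)(C)C)CCCS(=O)(=O)[C@@H](CO)C[C@@H]1O[Si](C)(C)C(C)(C)C | intermediate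
31 | bromo sulfone: 30 brominated at C1 (C1 configuration not defined, both epimers converge) | [K+].[O-]C(=O)C[C@H]1[C@H](O)/C=C(/CO[Si](C)(C)C(C)(C)C)CCC(Br)S(=O)(=O)[C@@H](CO)C[C@@H]1O[Si](C)(C)C(C)(C)C | intermediate
32 | episulfone: C1–C10 thiirane 1,1-dioxide, cis-fused (C2 and C9 cis; one of the two cis faces drawn, both give the same olefin) | [K+].[O-]C(=O)C[C@H]1[C@H](O)/C=C(/CO[Si](C)(C)C(C)(C)C)CC[C@H]2[C@@](CO)(C[C@@H]1O[Si](C)(C)C(C)(C)C)S2(=O)=O | intermediate
33 | diene carboxylate: potassium salt of the seco acid of 34 | [K+].[O-]C(=O)C[C@H]1[C@H](O)/C=C(/CO[Si](C)(C)C(C)(C)C)CC/C=C(/CO)C[C@@H]1O[Si](C)(C)C(C)(C)C | intermediate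
34 | ten-membered diene lactone: trans 6,12-lactone, C1=C10 and C4=C5 both ring-cis (both E by CIP), free C14 allylic alcohol, TBS ethers on O8 (8S) and O15 | C1C(=O)O[C@@H]2/C=C(/CO[Si](C)(C)C(C)(C)C)CC/C=C(/CO)C[C@H](O[Si](C)(C)C(C)(C)C)[C@@H]12 | intermediate
35 | Mannich base: 34 with CH2NMe2 on C11 (C11 configuration not defined) | CN(C)CC1C(=O)O[C@@H]2/C=C(/CO[Si](C)(C)C(C)(C)C)CC/C=C(/CO)C[C@H](O[Si](C)(C)C(C)(C)C)[C@@H]12 | intermediate
36 | ammonium iodide: N-methyl quaternary salt of 35 | C[N+](C)(C)CC1C(=O)O[C@@H]2/C=C(/CO[Si](C)(C)C(C)(C)C)CC/C=C(/CO)C[C@H](O[Si](C)(C)C(C)(C)C)[C@@H]12.[I-] | intermediate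
37 | methylene lactone: 34 with exocyclic C11=C13 | C=C1C(=O)O[C@@H]2/C=C(/CO[Si](C)(C)C(C)(C)C)CC/C=C(/CO)C[C@H](O[Si](C)(C)C(C)(C)C)[C@@H]12 | intermediate
38 | epoxy alcohol: (1R,10R)-1,10-epoxide of 37 with free C14 hydroxyl | C=C1C(=O)O[C@@H]2/C=C(/CO[Si](C)(C)C(C)(C)C)CC[C@H]3O[C@@]3(CO)C[C@H](O[Si](C)(C)C(C)(C)C)[C@@H]12 | intermediate
39 | triol: 38 with free hydroxyls at C8, C14 and C15 | C=C1C(=O)O[C@@H]2/C=C(/CO)CC[C@H]3O[C@@]3(CO)C[C@H](O)[C@@H]12 | intermediate
40 | enal diol: 39 with C15 formyl, free hydroxyls at C8 and C14 | C=C1C(=O)O[C@@H]2/C=C(/C=O)CC[C@H]3O[C@@]3(CO)C[C@H](O)[C@@H]12 | intermediate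
41 | CNP0211286.1 (1R,6R,7R,8S,10R; 8,14-diacetate, C15 enal, 1,10-epoxide, α-methylene trans-6,12-lactone) | C=C1C(=O)O[C@@H]2/C=C(/C=O)CC[C@H]3O[C@@]3(COC(C)=O)C[C@H](OC(C)=O)[C@@H]12 | target

Total step count: 24. Longest linear sequence: 21 steps (from 1 through steps 1, 3–8 and 11–24; steps 2, 9 and 10 make the two side fragments).

Steps most likely to fail

Step 19 (Ramberg–Bäcklund contraction). Deprotonation at the alkoxide-flanked C10 may be slow, so that the C1 bromide is brominated a second time or the C14 alkoxide loses formaldehyde by retro-aldol cleavage; the episulfone may also close trans and deliver the ring-trans olefin. The fallback installs the halogen before the sulfone exists and avoids hydroxide altogether; it sets out from sulfide 27 and returns at 34. N-Chlorosuccinimide (CH2Cl2, 0 °C) should chlorinate 27 α to sulfur at the unbranched C1, through the chlorosulfonium ylide, to give the α-chloro sulfide F1. Oxidation with mCPBA (2.2 equiv, CH2Cl2, −20 °C) gives the α-chloro sulfone PMB ether F2, and DDQ frees the C14 hydroxyl to give the α-chloro sulfone alcohol F3. KOtBu (THF, −78 → 0 °C) then carries out the classical Ramberg–Bäcklund reaction of a pre-formed α-halo sulfone, with the lactone left closed, to give 34.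

Step 16 (thioether macrocyclisation). Intermolecular S-alkylation and disulfide formation may outpace closure of the strained eleven-membered ring. The fallback delivers sulfur as free sulfide to a bis-electrophile, so that the ring can close at either carbon; it sets out from alcohol 23 and returns at 27. Mesylation (MsCl, Et3N, CH2Cl2, 0 °C) gives the chloro mesylate F4. Slow addition of F4 to Na2S·9H2O and NaI in DMF at high dilution lets sulfide take one carbon and the resulting thiolate close on the other; C10 is inverted once in either order, so the product is 27 with the same C10 configuration as in the main route.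

Step 21 (asymmetric epoxidation). The face chosen by the tartrate reagent may be the transannularly shielded face of the ten-membered ring (mismatched double stereodifferentiation), giving a stalled reaction or poor facial selectivity. The fallback places oxygen indirectly, on the face opposite to the one an electrophile attacks; it sets out from 37 and returns at 38. N-Bromosuccinimide in THF–H2O (0 °C) should add bromine from the open face and water anti at the tertiary C10 to give the bromohydrin F5 (C1 bromide, C10 hydroxyl). K2CO3 in acetone then closes the epoxide by intramolecular SN2 at C1 to give 38. The deactivated C4=C5 olefin (two allylic C–O bonds) and the conjugated methylene should be spared.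

Further compounds
F1 | step 19 | α-chloro sulfide: 27 chlorinated at C1 (C1 configuration not defined) | C1C(=O)O[C@@H]2/C=C(/CO[Si](C)(C)C(C)(C)C)CCC(Cl)S[C@@H](COCc3ccc(OC)cc3)C[C@H](O[Si](C)(C)C(C)(C)C)[C@@H]12
F2 | step 19 | α-chloro sulfone PMB ether: S,S-dioxide of F1 | C1C(=O)O[C@@H]2/C=C(/CO[Si](C)(C)C(C)(C)C)CCC(Cl)S(=O)(=O)[C@@H](COCc3ccc(OC)cc3)C[C@H](O[Si](C)(C)C(C)(C)C)[C@@H]12
F3 | step 19 | α-chloro sulfone alcohol: F2 with free C14 hydroxyl | C1C(=O)O[C@@H]2/C=C(/CO[Si](C)(C)C(C)(C)C)CCC(Cl)S(=O)(=O)[C@@H](CO)C[C@H](O[Si](C)(C)C(C)(C)C)[C@@H]12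
F4 | step 16 | chloro mesylate: C10 methanesulfonate of 23 (10S) | O=C1C[C@H]([C@@H](O[Si](C)(C)C(C)(C)C)C[C@H](OS(C)(=O)=O)COCc2ccc(OC)cc2)[C@@H](/C=C(/CO[Si](C)(C)C(C)(C)C)CCCCl)O1
F5 | step 21 | bromohydrin: 37 with C1 bromide and C10 hydroxyl, anti | C=C1C(=O)O[C@@H]2/C=C(/CO[Si](C)(C)C(C)(C)C)CC[C@H](Br)[C@](O)(CO)C[C@H](O[Si](C)(C)C(C)(C)C)[C@@H]12
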